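Take time first: the asked 12 h lies 1.26 powers of ten beyond the first spring sample, yet from 0.667 h to 2.50 h the spring readings move within their scatter of 1 percentage point. The asked flask is that spring run continued, so hold its plateau.

| setting | spring | winter | flask |
|---|---|---|---|
| starting complex | 0.10 M | 0.10 M | 0.10 M |
| incoming ligand | 0.070 M | 0.035 M | 0.0700 M |
| remark | the very flask that is asked about, followed so far | run made earlier |  |
| time |  |  | 12 h |

| run | time / h | starting complex / % | complex with two exchanged / % |
|---|---|---|---|
| spring | 0.667 | 40.8 | 16.0 |
| spring | 1.33 | 41.4 | 15.1 |
| spring | 2.00 | 40.6 | 14.7 |
| spring | 2.50 | 41.7 | 16.9 |
| winter | 0.667 | 52.0 | 7.0 |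
| winter | 1.50 | 52.3 | 6.2 |
| winter | 3.00 | 52.9 | 6.4 |
| winter | 5.00 | 52.6 | 6.7 |

(scatter of a reading: 1 percentage point)

- why nothing more happens at 12 h, or that something still does (it is still moving / all of the starting complex has reacted / the incoming ligand has run out first)
- share of the starting complex used up at 12 h
- complex with two exchanged at 12 h, in percent of the starting complex charged
- complex with one exchanged at 12 h, in percent of the starting complex charged

- what is said of leaving ligand includes crystals
- crystals is a solid; its amount is given per volume of the solution
- steps that have been proposed: starting complex + incoming ligand -> leaving ligand + complex with one exchanged; complex with one exchanged + incoming ligand -> leaving ligand + complex with two exchanged; complex with two exchanged + incoming ligand -> leaving ligand + complex with three exchanged; complex with three exchanged + incoming ligand -> leaving ligand + complex with four exchanged; crystals <-> leaving ligand; starting complex <-> dormant form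
- what has gone from starting complex into another species counts as reacted, even if it can come back
- the reaction counts as stopped when no species that holds the starting complex changes by six tenths of a point or more over the second half of the time

Take incoming ligand as the limiting reagent behind the plateau, and reckon with the ligand budget, c(incoming ligand) over c(starting complex) as charged: 70.0% in spring, 35.0% in winter, one ligand per exchange. The spring mean of starting complex, 41.1%, gives a conversion of 58.9%, and complex with two exchanged reads 15.7%.

Now go to winter, where starting complex reads a mean of 52.4% and so lost 47.6%, more than the winter budget, so part of it must be dormant form. Subtract one ligand for each second exchange, using the winter reading 6.58%, and the dormant form over starting complex comes to 0.365. Carry that ratio to spring: the budget then leaves 10.4% as the extra cost of complexes with three and four exchanged.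

The weak link is that winter was charged nothing for this cost. Reforge it with logarithms: the two-exchanged level differs between the runs by 0.377 powers of ten, so assume that the cost of the higher complexes differs by double that, and take off 0.755 powers. Winter's cost becomes 1.84%, and the ratio 0.400. Spring then has 42.4% exchanged and a surplus of 11.9%. Each higher complex costs two or three extra ligands, so average both divisions, which leaves complex with one exchanged at 21.8%.

The forecast, “the incoming ligand has simply run out”, answers: the incoming ligand has run out first, with conversion 58.9%, complex with two exchanged 15.7% and complex with one exchanged 21.5%, the last below my figure.

The flask answers: the incoming ligand has run out first, with conversion 59.2%, complex with two exchanged 15.7% and complex with one exchanged 22.1%.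

    starting complex + incoming ligand → leaving ligand + complex with one exchanged (k = 0.901 /M/s)
    complex with one exchanged + incoming ligand → leaving ligand + complex with two exchanged (k = 1.77 /M/s)
    complex with two exchanged + incoming ligand → leaving ligand + complex with three exchanged (k = 1.04 /M/s)
    complex with three exchanged + incoming ligand → leaving ligand + complex with four exchanged (k = 1.63 /M/s)
    crystals ⇌ leaving ligand, rate k5*(cs5 - [leaving ligand]) while solid is left; crystals form when [leaving ligand] > cs5 (solubility = 1.60 mM, k = 0.611 /s)
    starting complex ⇌ dormant form (K = 0.400, k = 0.0197 /s)

The exchange steps ran while incoming ligand was there, its half-life by the first step being 0.22 min at 0.00255 h, and nearly all of the conversion stood at 0.429 min. From 1.20 h to 12.0 h incoming ligand stood at 0% and the flask's amounts read the same, with exchanges counted over its complexes reaching 70.0% against the budget of 70.0%. The neighbour flask with 0.060 M of starting complex has a budget of 117%, and its complexes hold 117%.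

The earlier runs and the new flask come from a simulation for an exercise; noise was put on by code.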